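In a closed flask the Q charged stays counted, so each fall in a reading of Q is a molecule that has taken a fork: alone towards J, or with a partner, as in X or E.

| flask | Q | remark | time |
|---|---|---|---|
| teal | 0.0036 M | run made earlier |  |
| grey | 0.021 M | run made earlier |  |
| green | 0.059 M | run made earlier |  |
| Wednesday's | 0.0050 M |  | 1.0 h |
| Friday's | 0.080 M |  | 1.0 h |
| Sunday's | 0.020 M |  | 1.0 h |
| Monday's | 0.010 M |  | 1.0 h |
| Saturday's | 0.0060 M |  | 1.0 h |

| run | time / min | J / % | Q / % |
|---|---|---|---|
| teal | 3.00 | 26.3 | 44.2 |
| teal | 6.00 | 37.7 | 23.6 |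
| teal | 12.0 | 45.2 | 7.2 |
| teal | 20.0 | 49.4 | 4.7 |
| teal | 40.0 | 51.5 | 1.6 |
| grey | 3.00 | 18.3 | 18.6 |
| grey | 6.00 | 21.6 | 8.5 |
| grey | 12.0 | 22.1 | 3.2 |
| grey | 20.0 | 25.4 | 1.5 |
| grey | 40.0 | 25.2 | 3.2 |
| green | 4.00 | 10.6 | 6.5 |
| green | 10.0 | 13.4 | 1.6 |
| green | 20.0 | 12.5 | 0 |
| green | 30.0 | 14.6 | 0 |
| green | 40.0 | 15.0 | 1.8 |

(readings scatter by 1 percentage point)

- a species is counted by the Q in it: one X or E counts as two
- amounts and yields of J count E too
- the earlier runs were read with a standard deviation of 1 percentage point
- steps under discussion: 2 Q -> X; Q + J <-> E; Q <-> J; J <-> Z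
- in an amount of J, one E counts as one J

- all flasks from highest to lowest amount of J, in percent of the Q charged, at 1.0 h (Wednesday's / Friday's / Sunday's / Monday's / Saturday's)
- the amount of J, in percent of the Q charged of the flask you put first, at 1.0 h
- the amount of J, in percent of the Q charged of the flask you put last, at 1.0 h

I first read the fork from the fall of Q. Over the first 3.00 min, the teal run lost Q at 0.272 min⁻¹ at a mean Q of 0.00246 M, and the grey run lost it at 0.561 min⁻¹ at 0.0102 M. A straight line through these two gives a first-order part of 0.180 min⁻¹ and puts the even point, the concentration of Q at which a molecule is as likely to go alone as to meet a partner, at 0.00480 M. With x as the charge over the even point, a selectivity factor, the fraction of the charge leaving alone is ln(1+x)/x: 74.6% for teal, 38.5% for grey and 21.1% for green.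

The second way is the last reading of J: 51.5%, 25.2% and 15.0%. The two ways part, but evenly, since reading over reckoning comes to 69.0%, 65.5% and 71.1%. So I took the J reading to be the one that cheats as a count of the fork: about 68.6% of what left alone stands as J, and I read the remainder as Z, held by a balance J <-> Z.

My first-order half-life of 3.85 min is far shorter than 1.0 h, so I took the plateau. Since ln(1+x)/x falls as x rises, my order ran down the charges, from Wednesday's to Friday's, and my reckoning gave 47.0% for Wednesday's and 11.8% for Friday's.

The forecast gave Wednesday's > Saturday's > Monday's > Sunday's > Friday's, with 47% first and 13% last, holding that “yield falls steadily with charge, and the order follows concentration”. My order and top match it; my low stands 1.2 percentage points under it.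

The flasks gave Wednesday's > Saturday's > Monday's > Sunday's > Friday's, with 45.6% in Wednesday's against my 47.0%, and 11.0% in Friday's against my 11.8%.

    2 Q → X (k = 23.0 M⁻¹ min⁻¹)
    Q + J ⇌ E, settled at all times (K = 69.0 M⁻¹)
    Q ⇌ J (K = 20.0, k = 0.170 min⁻¹)
    J ⇌ Z (K = 0.330, k = 0.270 min⁻¹)

In Wednesday's, just after the start, the forward step from Q to J used Q at 0.74 of the rate of the turning of 2 Q into X, but at 1.00 h the same ratio stood at 34, far higher. By 1.28 min, far shorter than 1.0 h, the turning of 2 Q into X in Wednesday's had reached the midpoint of its turnover up to 1.0 h. For a neighbour of Wednesday's charged with 0.0013 M of Q, the even point and the kept share give 60.7% of J, and that flask stood at 61.7%.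

The numbers in the tables were computed on assumed constants, noise included.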